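**Strategy.** Everything rests on reading the six-membered ring, a cyclohexene with a methyl group on one alkene carbon and the side chain on the sp3 carbon para to it, as the cycloadduct of isoprene with an acrylic dienophile whose carbonyl carbon ends up as side-chain C1 (C1 = ring-bound alkene carbon, C12 = ketone, C21 = isopropyl CH). A single copper-catalysed asymmetric Diels–Alder reaction of isoprene with achiral 3-acryloyloxazolidin-2-one makes the ring, both new ring bonds and the ring stereocentre. The acyl group is then elaborated to the C1 methylidene and a (Z)-alkenyl iodide at C5, which a Negishi coupling joins at C5–C6 to a chiral-pool keto iodide (C6–C21).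

Key step: step 2

Remark: the target is read as ring stereocentre R, C4=C5 Z (C3 and C6 cis), C9 R, C13 R, C17 S; the (R,R) ligand is specified because its tert-butyl group is expected to cover the alpha-Re face of the chelated dienophile.

Step 1
Reactants: 1 oxazolidin-2-one; 2 acryloyl chloride
Product: 3 3-acryloyloxazolidin-2-one
Conditions: Et3N, LiCl, THF, −20 °C → rt
Reagents that add atoms: none
Why: N-acylation of the carbamate nitrogen by the acid chloride, with LiCl/Et3N providing mild deprotonation so that the acryloyl group is not polymerised or attacked in a conjugate sense.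

Step 2
Reactants: 3 3-acryloyloxazolidin-2-one; 4 isoprene
Product: 5 (R)-3-(4-methylcyclohex-3-ene-1-carbonyl)oxazolidin-2-one
Conditions: Cu(SbF6)2 complex of 2,2'-isopropylidenebis[(4R)-4-tert-butyl-2-oxazoline] (10 mol%, made from CuCl2, the ligand and AgSbF6), isoprene (5 equiv), CH2Cl2, 0 °C → rt
Reagents that add atoms: none
Why: The imide binds the cationic copper centre (divalent copper, square planar) through both carbonyl oxygens, which holds the acryloyl group s-cis and lowers its LUMO, and isoprene then adds in a concerted, asynchronous, suprafacial [4+2] cycloaddition. The closest known reaction type is the bis(oxazoline)–copper-catalysed Diels–Alder reaction of N-acryloyl oxazolidinones with acyclic dienes. The cyclohexene ring is closed by the intermolecular cycloaddition itself: the bond from the acyl-bearing carbon to the CH2 next to the ring CH= and the CH2–CH2 bond are formed in the same event. The one new stereocentre is set by the ligand, whose tert-butyl group next to the bound alkene is expected to cover the alpha-Re face in the (R,R) series, so the diene bonds to the alpha-Si face and the acyl-bearing carbon becomes R. The step needs facial and para regioselectivity; the two-point binding of the imide secures the first, and the second follows from the methyl group of isoprene, which enlarges the HOMO coefficient at the adjacent CH2 terminus so that this carbon bonds to the beta carbon of the dienophile.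

Step 3
Reactants: 5 (R)-3-(4-methylcyclohex-3-ene-1-carbonyl)oxazolidin-2-one
Product: 6 (R)-N-methoxy-N,4-dimethylcyclohex-3-ene-1-carboxamide
Conditions: MeNHOMe·HCl, AlMe3, CH2Cl2, 0 °C → rt; Rochelle salt work-up
Reagents that add atoms: N,O-dimethylhydroxylamine hydrochloride, CNOC.Cl
Why: Transamidation of the activated imide by the aluminium amide formed in the flask (Weinreb amide formation) attacks the exocyclic acyl group, and the non-basic reagent should leave the alpha stereocentre untouched.

Step 4
Reactants: 6 (R)-N-methoxy-N,4-dimethylcyclohex-3-ene-1-carboxamide; 7 [2-(1,3-dioxolan-2-yl)ethyl]magnesium bromide (commercial THF solution)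
Product: 8 3-(1,3-dioxolan-2-yl)-1-[(1R)-4-methylcyclohex-3-en-1-yl]propan-1-one
Conditions: THF, 0 °C → rt; aq NH4Cl
Reagents that add atoms: none
Why: Weinreb ketone synthesis, in which the Grignard reagent adds once to give a chelated tetrahedral intermediate that releases the ketone only on quench, so over-addition and enolisation at the ring stereocentre are avoided.

Step 5
Reactants: 8 3-(1,3-dioxolan-2-yl)-1-[(1R)-4-methylcyclohex-3-en-1-yl]propan-1-one
Product: 9 2-{3-[(1R)-4-methylcyclohex-3-en-1-yl]but-3-en-1-yl}-1,3-dioxolane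
Conditions: Cp2TiMe2 (2.5 equiv), toluene–THF, 65 °C, dark
Reagents that add atoms: dimethyltitanocene Cp2TiMe2, C[Ti](C)(C1C=CC=C1)C1C=CC=C1
Why: Petasis methylenation through Cp2Ti=CH2 and an oxatitanacyclobutane is non-basic, so the enolisable ketone is converted into the 1,1-disubstituted alkene without epimerising the adjacent ring stereocentre, and the acetal is inert.

Step 6
Reactants: 9 2-{3-[(1R)-4-methylcyclohex-3-en-1-yl]but-3-en-1-yl}-1,3-dioxolane
Product: 10 4-[(1R)-4-methylcyclohex-3-en-1-yl]pent-4-enal
Conditions: PPTS (cat.), acetone–H2O, reflux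
Reagents that add atoms: water, O
Why: Acetal hydrolysis under weakly acidic pyridinium catalysis should free the aldehyde without protonating the trisubstituted ring alkene or the 1,1-disubstituted alkene.

Step 7
Reactants: 10 4-[(1R)-4-methylcyclohex-3-en-1-yl]pent-4-enal; 11 ethyltriphenylphosphonium iodide
Product: 15 (4R)-4-[(5Z)-6-iodohepta-1,5-dien-2-yl]-1-methylcyclohex-1-ene, via ethylidenetriphenylphosphorane 12 (not isolated), via (1-iodoethyl)triphenylphosphonium iodide 13 (not isolated), via (1-iodoethylidene)triphenylphosphorane 14 (not isolated)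
Conditions: 11, n-BuLi, THF, rt; I2, −78 °C; NaHMDS, −78 → −20 °C; then 10, −78 → −20 °C
Reagents that add atoms: iodine, II
Why: Stork–Zhao-type Wittig olefination with the unstabilised alpha-iodo ylide proceeds under kinetic control through the cis-oxaphosphetane, which should place iodine cis to the C3 chain and give the (Z)-2-iodoalkene carrying I and CH3 on C5.

Step 8
Reactants: 16 (S)-citronellyl bromide [(6S)-8-bromo-2,6-dimethyloct-2-ene]
Product: 17 (S)-1-bromo-3,7-dimethyloctane
Conditions: H2 (1 atm), PtO2, EtOAc, rt
Reagents that add atoms: none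
Why: Heterogeneous catalytic hydrogenation saturates the trisubstituted alkene to the isopropyl terminus while the primary bromide and the remote stereocentre (future C17) are not affected.

Step 9
Reactants: 18 (S)-3-bromo-2-methylpropan-1-ol
Product: 19 (S)-(3-bromo-2-methylpropoxy)(tert-butyl)dimethylsilane
Conditions: TBSCl, imidazole, CH2Cl2, rt
Reagents that add atoms: tert-butyldimethylsilyl chloride, CC(C)(C)[Si](C)(C)Cl
Why: Imidazole-promoted silylation masks the acidic hydroxyl group before the organometallic coupling and touches no bond at the stereocentre (future C13).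

Step 10
Reactants: 17 (S)-1-bromo-3,7-dimethyloctane; 19 (S)-(3-bromo-2-methylpropoxy)(tert-butyl)dimethylsilane
Product: 21 tert-butyldimethyl{[(2R,6S)-2,6,10-trimethylundecyl]oxy}silane, via (S)-3,7-dimethyloctylmagnesium bromide 20 (not isolated)
Conditions: 17, Mg, THF, reflux; then 19, Li2CuCl4 (3 mol%), NMP, THF, 0 °C → rt
Reagents that add atoms: magnesium, [Mg] (retained in 20 only)
Why: Copper-catalysed alkyl–alkyl cross-coupling of a primary Grignard reagent with a primary bromide forms C14–C15 by substitution at CH2 carbons only, so both methyl-bearing stereocentres are carried through unchanged.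

Step 11
Reactants: 21 tert-butyldimethyl{[(2R,6S)-2,6,10-trimethylundecyl]oxy}silane
Product: 24 (2R,6S)-2,6,10-trimethylundecanoic acid, via (2R,6S)-2,6,10-trimethylundecan-1-ol 22 (not isolated), via (2R,6S)-2,6,10-trimethylundecanal 23 (not isolated)
Conditions: CrO3, H2SO4, H2O, acetone, 0 °C → rt
Reagents that add atoms: water, O
Why: Jones oxidation, in which the aqueous sulfuric acid cleaves the primary silyl ether and chromic acid oxidises the freed alcohol through the aldehyde hydrate to the acid quickly enough that the alpha-methyl stereocentre should not epimerise.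

Step 12
Reactants: 24 (2R,6S)-2,6,10-trimethylundecanoic acid
Product: 25 (2R,6S)-N-methoxy-N,2,6,10-tetramethylundecanamide
Conditions: MeNHOMe·HCl, EDC·HCl, DMAP (cat.), N-methylmorpholine, CH2Cl2, 0 °C → rt
Reagents that add atoms: N,O-dimethylhydroxylamine hydrochloride, CNOC.Cl
Why: Carbodiimide-mediated amide coupling gives the Weinreb amide, and an alpha-alkyl acid without an alpha heteroatom is not prone to epimerise through the activated ester.

Step 13
Reactants: 26 (R)-citronellyl bromide [(6R)-8-bromo-2,6-dimethyloct-2-ene]; 25 (2R,6S)-N-methoxy-N,2,6,10-tetramethylundecanamide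
Product: 28 (6R,10R,14S)-2,6,10,14,18-pentamethylnonadec-2-en-9-one, via (R)-citronellylmagnesium bromide 27 (not isolated)
Conditions: 26, Mg, THF, 40 °C; then 25, THF, 0 °C → rt; aq NH4Cl
Reagents that add atoms: magnesium, [Mg] (retained in 27 only)
Why: Weinreb ketone synthesis forms the C11–C12 bond and the C12 ketone directly, the stable chelate preventing over-addition and keeping the alpha-methyl centre (C13) away from base until a mild quench.

Step 14
Reactants: 28 (6R,10R,14S)-2,6,10,14,18-pentamethylnonadec-2-en-9-one
Product: 30 (4R,8R,12S)-4,8,12,16-tetramethyl-7-oxoheptadecanal, via the secondary ozonide 29 (not isolated)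
Conditions: O3, CH2Cl2, −78 °C; then PPh3, −78 °C → rt
Reagents that add atoms: ozone, [O-][O+]=O
Why: Ozonolysis with reductive work-up cleaves the only alkene present, and PPh3 reduces the ozonide to the C6 aldehyde and acetone under neutral conditions.

Step 15
Reactants: 30 (4R,8R,12S)-4,8,12,16-tetramethyl-7-oxoheptadecanal
Product: 31 (4R,8R,12S)-1-hydroxy-4,8,12,16-tetramethylheptadecan-7-one
Conditions: NaBH4, EtOH–CH2Cl2, −78 °C
Reagents that add atoms: none
Why: Chemoselective borohydride reduction, since at −78 °C the unhindered aldehyde is reduced far faster than the alpha-branched dialkyl ketone and the cold, weakly basic medium should not epimerise C13.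

Step 16
Reactants: 31 (4R,8R,12S)-1-hydroxy-4,8,12,16-tetramethylheptadecan-7-one
Product: 32 (4S,8R,12S)-1-iodo-4,8,12,16-tetramethylheptadecan-7-one
Conditions: I2, PPh3, imidazole, CH2Cl2, 0 °C → rt
Reagents that add atoms: iodine, II
Why: Appel reaction, an SN2 displacement of the alkoxyphosphonium ion at the primary carbon buffered by imidazole; the descriptor at C4 changes from R to S only because the iodo-bearing branch now outranks the keto branch.

Step 17
Reactants: 32 (4S,8R,12S)-1-iodo-4,8,12,16-tetramethylheptadecan-7-one; 15 (4R)-4-[(5Z)-6-iodohepta-1,5-dien-2-yl]-1-methylcyclohex-1-ene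
Product: 34 (6S,10R,14R,18Z)-2,6,10,14,18-pentamethyl-22-[(1R)-4-methylcyclohex-3-en-1-yl]tricosa-18,22-dien-11-one, via [(4S,8R,12S)-4,8,12,16-tetramethyl-7-oxoheptadecyl]zinc iodide 33 (not isolated)
Conditions: 32, Zn dust (BrCH2CH2Br, Me3SiCl activation), LiCl, THF, 25–40 °C; then 15, PdCl2(dppf) (5 mol%), THF, rt → 40 °C
Reagents that add atoms: zinc, [Zn] (retained in 33 only)
Why: Negishi coupling, in which zinc inserts into the primary C–I bond to give an alkylzinc iodide that tolerates the ketone, and oxidative addition, transmetalation and reductive elimination at palladium keep the alkenyl geometry, so C6 should end up cis to C3 (the 4Z alkene).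

**Compound list**

1 | oxazolidin-2-one | O=C1NCCO1 | starting material
2 | acryloyl chloride | C=CC(Cl)=O | starting material
3 | 3-acryloyloxazolidin-2-one | C=CC(=O)N1CCOC1=O | intermediate
4 | isoprene | C=CC(C)=C | starting material
5 | (R)-3-(4-methylcyclohex-3-ene-1-carbonyl)oxazolidin-2-one | O=C(N1CCOC1=O)[C@H]1CC=C(C)CC1 | intermediate
6 | (R)-N-methoxy-N,4-dimethylcyclohex-3-ene-1-carboxamide | CON(C)C(=O)[C@H]1CC=C(C)CC1 | intermediate
7 | [2-(1,3-dioxolan-2-yl)ethyl]magnesium bromide | Br[Mg]CCC1OCCO1 | starting material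
8 | 3-(1,3-dioxolan-2-yl)-1-[(1R)-4-methylcyclohex-3-en-1-yl]propan-1-one | O=C(CCC1OCCO1)[C@H]1CC=C(C)CC1 | intermediate
9 | 2-{3-[(1R)-4-methylcyclohex-3-en-1-yl]but-3-en-1-yl}-1,3-dioxolane | C=C(CCC1OCCO1)[C@H]1CC=C(C)CC1 | intermediate
10 | 4-[(1R)-4-methylcyclohex-3-en-1-yl]pent-4-enal | C=C(CCC=O)[C@H]1CC=C(C)CC1 | intermediate
11 | ethyltriphenylphosphonium iodide | CC[P+](c1ccccc1)(c1ccccc1)c1ccccc1.[I-] | starting material
12 | ethylidenetriphenylphosphorane | CC=P(c1ccccc1)(c1ccccc1)c1ccccc1 | intermediate
13 | (1-iodoethyl)triphenylphosphonium iodide | CC(I)[P+](c1ccccc1)(c1ccccc1)c1ccccc1.[I-] | intermediate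
14 | (1-iodoethylidene)triphenylphosphorane | CC(I)=P(c1ccccc1)(c1ccccc1)c1ccccc1 | intermediate
15 | (4R)-4-[(5Z)-6-iodohepta-1,5-dien-2-yl]-1-methylcyclohex-1-ene | C=C(CC/C=C(/C)I)[C@H]1CC=C(C)CC1 | intermediate
16 | (S)-citronellyl bromide, (6S)-8-bromo-2,6-dimethyloct-2-ene | BrCC[C@@H](C)CCC=C(C)C | starting material
17 | (S)-1-bromo-3,7-dimethyloctane | BrCC[C@@H](C)CCCC(C)C | intermediate
18 | (S)-3-bromo-2-methylpropan-1-ol | OC[C@H](C)CBr | starting material
19 | (S)-(3-bromo-2-methylpropoxy)(tert-butyl)dimethylsilane | CC(C)(C)[Si](C)(C)OC[C@H](C)CBr | intermediate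
20 | (S)-3,7-dimethyloctylmagnesium bromide | Br[Mg]CC[C@@H](C)CCCC(C)C | intermediate
21 | tert-butyldimethyl{[(2R,6S)-2,6,10-trimethylundecyl]oxy}silane | CC(C)(C)[Si](C)(C)OC[C@H](C)CCC[C@@H](C)CCCC(C)C | intermediate
22 | (2R,6S)-2,6,10-trimethylundecan-1-ol | OC[C@H](C)CCC[C@@H](C)CCCC(C)C | intermediate
23 | (2R,6S)-2,6,10-trimethylundecanal | O=C[C@H](C)CCC[C@@H](C)CCCC(C)C | intermediate
24 | (2R,6S)-2,6,10-trimethylundecanoic acid | OC(=O)[C@H](C)CCC[C@@H](C)CCCC(C)C | intermediate
25 | (2R,6S)-N-methoxy-N,2,6,10-tetramethylundecanamide | CON(C)C(=O)[C@H](C)CCC[C@@H](C)CCCC(C)C | intermediate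
26 | (R)-citronellyl bromide, (6R)-8-bromo-2,6-dimethyloct-2-ene | BrCC[C@H](C)CCC=C(C)C | starting material
27 | (R)-citronellylmagnesium bromide | Br[Mg]CC[C@H](C)CCC=C(C)C | intermediate
28 | (6R,10R,14S)-2,6,10,14,18-pentamethylnonadec-2-en-9-one | CC(C)=CCC[C@@H](C)CCC(=O)[C@H](C)CCC[C@@H](C)CCCC(C)C | intermediate
29 | 3,3-dimethyl-5-[(3R,7R,11S)-3,7,11,15-tetramethyl-6-oxohexadecyl]-1,2,4-trioxolane (ozonide, mixture at the ring carbon) | CC1(C)OOC(CC[C@@H](C)CCC(=O)[C@H](C)CCC[C@@H](C)CCCC(C)C)O1 | intermediate
30 | (4R,8R,12S)-4,8,12,16-tetramethyl-7-oxoheptadecanal | O=CCC[C@@H](C)CCC(=O)[C@H](C)CCC[C@@H](C)CCCC(C)C | intermediate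
31 | (4R,8R,12S)-1-hydroxy-4,8,12,16-tetramethylheptadecan-7-one | OCCC[C@@H](C)CCC(=O)[C@H](C)CCC[C@@H](C)CCCC(C)C | intermediate
32 | (4S,8R,12S)-1-iodo-4,8,12,16-tetramethylheptadecan-7-one | ICCC[C@@H](C)CCC(=O)[C@H](C)CCC[C@@H](C)CCCC(C)C | intermediate
33 | [(4S,8R,12S)-4,8,12,16-tetramethyl-7-oxoheptadecyl]zinc iodide | I[Zn]CCC[C@@H](C)CCC(=O)[C@H](C)CCC[C@@H](C)CCCC(C)C | intermediate
34 | (6S,10R,14R,18Z)-2,6,10,14,18-pentamethyl-22-[(1R)-4-methylcyclohex-3-en-1-yl]tricosa-18,22-dien-11-one | C=C(CC/C=C(/C)CCC[C@@H](C)CCC(=O)[C@H](C)CCC[C@@H](C)CCCC(C)C)[C@H]1CC=C(C)CC1 | target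

**Step count.** Total: 17 steps. Longest linear sequence: 9 steps (steps 8, 10, 11, 12, 13, 14, 15, 16, 17, from 16 to 34); the ring branch (steps 1–7, then 17) is 8 steps.

**Steps most likely to fail**

Step 2. Facial discrimination may be insufficient, because a diene with no substituent at its reacting termini sits less tightly in the chiral pocket. The minor enantiomer would then be carried forward and would surface as a diastereomer after step 17. Fallback (auxiliary control in place of catalyst control), setting out from 2 and 4 and coming back at 6: commercial (S)-4-benzyloxazolidin-2-one is N-acylated with 2 to give (S)-3-acryloyl-4-benzyloxazolidin-2-one F1. An Et2AlCl-promoted Diels–Alder reaction with 4 in CH2Cl2 at −100 °C (chelated aluminium imide, diene approaching anti to the benzyl group) should give (S)-4-benzyl-3-[(R)-4-methylcyclohex-3-ene-1-carbonyl]oxazolidin-2-one F2. F2 can be purified to a single diastereomer and is transamidated as in step 3 to rejoin the route at 6.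

Step 7. Iodination of the ylide may be incomplete (leading to the iodine-free ethylidene alkene), the iodo ylide may decompose before it meets the aldehyde, and the Z preference may erode. Fallback (stepwise stereoselective cross-coupling in place of olefination), setting out from 10 and coming back at 34: dibromo-olefination of the Corey–Fuchs type (CBr4, PPh3, CH2Cl2, 0 °C) should give (4R)-4-(6,6-dibromohexa-1,5-dien-2-yl)-1-methylcyclohex-1-ene F3. Palladium-catalysed trans-selective monomethylation (MeZnCl, PdCl2(DPEphos), THF) replaces the bromine trans to the chain and should give (4R)-4-[(5Z)-6-bromohepta-1,5-dien-2-yl]-1-methylcyclohex-1-ene F4. F4 takes the place of 15 in the coupling with 33 in step 17 and so reaches 34.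

Step 17. Zinc insertion next to a ketone-bearing chain may be slow or incomplete, the organozinc may be protonated, and sluggish transmetalation may lead to reduction, homocoupling or partial loss of alkene geometry. Fallback (reversed polarity of the C5–C6 coupling), setting out from 15 and 32 and coming back at 34: iodine–lithium exchange on 15 (t-BuLi, Et2O, −78 °C) should give {(2E)-6-[(1R)-4-methylcyclohex-3-en-1-yl]hepta-2,6-dien-2-yl}lithium F5 with retained geometry. ZnCl2 converts it into chloro{(2Z)-6-[(1R)-4-methylcyclohex-3-en-1-yl]hepta-2,6-dien-2-yl}zinc F6. F6 is coupled with the unactivated primary iodide 32 in an alkyl-electrophile Negishi coupling (Pd2(dba)3, tricyclopentylphosphine, N-methylimidazole, THF–NMP, 80 °C) to give 34.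

**Further compounds**

F1 | step 2 | (S)-3-acryloyl-4-benzyloxazolidin-2-one | C=CC(=O)N1[C@@H](Cc2ccccc2)COC1=O
F2 | step 2 | (S)-4-benzyl-3-[(R)-4-methylcyclohex-3-ene-1-carbonyl]oxazolidin-2-one | O=C([C@H]1CC=C(C)CC1)N1[C@@H](Cc2ccccc2)COC1=O
F3 | step 7 | (4R)-4-(6,6-dibromohexa-1,5-dien-2-yl)-1-methylcyclohex-1-ene | C=C(CCC=C(Br)Br)[C@H]1CC=C(C)CC1
F4 | step 7 | (4R)-4-[(5Z)-6-bromohepta-1,5-dien-2-yl]-1-methylcyclohex-1-ene | C=C(CC/C=C(/C)Br)[C@H]1CC=C(C)CC1
F5 | step 17 | {(2E)-6-[(1R)-4-methylcyclohex-3-en-1-yl]hepta-2,6-dien-2-yl}lithium | C=C(CC/C=C(/C)[Li])[C@H]1CC=C(C)CC1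
F6 | step 17 | chloro{(2Z)-6-[(1R)-4-methylcyclohex-3-en-1-yl]hepta-2,6-dien-2-yl}zinc | C=C(CC/C=C(/C)[Zn]Cl)[C@H]1CC=C(C)CC1
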